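**Plan**

- Retrosynthesis: the fourteen phenols are masked as methyl ethers, and all five diaryl ether O-C4 bonds are then cut at once by putting a carbonyl back between each ether oxygen and C4 of the next ring. Every ether oxygen sits on C1 of one ring, between the oxygenated C2 and C6, and reaches C4 of the next ring (rings A to F, ring A being the 2,4,6-trihydroxyphenyl end). That is the pattern of an aryl 4-oxy-3,5-dimethoxybenzoate with its carbonyl carbon removed.
- The resulting pentaester is cut at its five C(acyl)-O bonds into 3,4,5-trimethoxybenzoic acid (ring F), four syringaldehyde units (rings E, D, C, B; CHO is the masked CO2H) and 2,4,6-trimethoxyphenol (ring A).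
- Forward: the chain is joined from ring F toward ring A by alternating Steglich esterification and Pinnick oxidation (F-E, F-E-D, F-E-D-C, F-E-D-C-B), ring A is esterified last, five CO units are extruded in one operation, and BBr3 frees the phenols.
- No ring is formed and the target has no stereocentre, so there is no stereochemistry to set.

Key step: step 10

Shorthand: TMB = 3,4,5-trimethoxybenzoyl; Syr = the 4-oxy-3,5-dimethoxybenzoyl unit -O-C6H2(OMe)2-C(=O)-, bound through its phenol oxygen to the carbonyl before it; DIC = N,N'-diisopropylcarbodiimide; dcypt = 3,4-bis(dicyclohexylphosphino)thiophene.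

Remark on step 10: the five CO extrusions have no fixed order, so the partly decarbonylated ester-ethers form a statistical family that converges on one product; they are not numbered.

**Route**

Step 1
Reactants: 1 3,4,5-trimethoxybenzoic acid; 2 syringaldehyde (4-hydroxy-3,5-dimethoxybenzaldehyde)
Product: 3 4-formyl-2,6-dimethoxyphenyl 3,4,5-trimethoxybenzoate (rings F-E aldehyde)
Conditions: DIC (1.2 equiv), DMAP (0.2 equiv), CH2Cl2, 0 °C to rt
Reagents that add atoms: none
Why: Steglich esterification, in which the carbodiimide converts acid 1 into an O-acylisourea that DMAP relays as an acylpyridinium ion reactive enough to acylate the di-ortho-methoxy phenol of 2, while the aldehyde of 2 is inert and is carried as the masked carboxyl of ring E.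

Step 2
Reactants: 3 4-formyl-2,6-dimethoxyphenyl 3,4,5-trimethoxybenzoate
Product: 4 3,5-dimethoxy-4-[(3,4,5-trimethoxybenzoyl)oxy]benzoic acid (TMB-Syr-OH, rings F-E acid)
Conditions: NaClO2, NaH2PO4, 2-methyl-2-butene, t-BuOH/THF/H2O, 0 °C to rt; then dilute HCl to pH 3
Reagents that add atoms: sodium chlorite NaClO2, [Na+].[O-]Cl=O
Why: Pinnick oxidation, in which chlorous acid adds to the aldehyde and fragments to the carboxylic acid in a weakly acidic buffer that does not hydrolyse the aryl ester, with 2-methyl-2-butene consuming the hypochlorous acid before it can chlorinate the methoxyarenes.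

Step 3
Reactants: 4 TMB-Syr-OH; 2 syringaldehyde
Product: 5 4-formyl-2,6-dimethoxyphenyl 3,5-dimethoxy-4-[(3,4,5-trimethoxybenzoyl)oxy]benzoate (rings F-E-D aldehyde)
Conditions: DIC (1.3 equiv), DMAP (0.3 equiv), 2 (1.5 equiv), CH2Cl2, 0 °C to rt
Reagents that add atoms: none
Why: Steglich esterification as in step 1, with phenol 2 in excess so that the acylpyridinium ion derived from 4 is consumed faster than DMAP or phenoxide can attack the ester link already present.

Step 4
Reactants: 5 rings F-E-D aldehyde
Product: 6 4-({3,5-dimethoxy-4-[(3,4,5-trimethoxybenzoyl)oxy]benzoyl}oxy)-3,5-dimethoxybenzoic acid (TMB-Syr2-OH, rings F-E-D acid)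
Conditions: NaClO2, NaH2PO4, 2-methyl-2-butene, t-BuOH/THF/H2O, 0 °C to rt; then dilute HCl to pH 3
Reagents that add atoms: sodium chlorite NaClO2, [Na+].[O-]Cl=O
Why: Pinnick oxidation as in step 2, chemoselective for the only aldehyde and run cold and buffered so that both aryl ester links survive.

Step 5
Reactants: 6 TMB-Syr2-OH; 2 syringaldehyde
Product: 7 4-formyl-2,6-dimethoxyphenyl ester of acid 6 (TMB-Syr2-O-C6H2(OMe)2-CHO, rings F-E-D-C aldehyde, three ester links)
Conditions: DIC (1.3 equiv), DMAP (0.3 equiv), 2 (1.5 equiv), CH2Cl2, 0 °C to rt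
Reagents that add atoms: none
Why: Steglich esterification of the same kind as steps 1 and 3, the methoxy groups on every ring keeping the growing oligoester soluble in CH2Cl2 so that the coupling stays homogeneous.

Step 6
Reactants: 7 rings F-E-D-C aldehyde
Product: 8 TMB-Syr3-OH (rings F-E-D-C acid; the CHO of 7 turned into CO2H)
Conditions: NaClO2, NaH2PO4, 2-methyl-2-butene, t-BuOH/THF/H2O, 0 °C to rt; then dilute HCl to pH 3
Reagents that add atoms: sodium chlorite NaClO2, [Na+].[O-]Cl=O
Why: Pinnick oxidation as in step 2, the THF cosolvent keeping the larger aldehyde in solution while the buffered medium spares the three aryl esters.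

Step 7
Reactants: 8 TMB-Syr3-OH; 2 syringaldehyde
Product: 9 4-formyl-2,6-dimethoxyphenyl ester of acid 8 (TMB-Syr3-O-C6H2(OMe)2-CHO, rings F-E-D-C-B aldehyde, four ester links)
Conditions: DIC (1.3 equiv), DMAP (0.3 equiv), 2 (1.5 equiv), CH2Cl2, 0 °C to rt
Reagents that add atoms: none
Why: Steglich esterification as in steps 1, 3 and 5, repeating a coupling between the same two functional groups, a 4-aroyloxy-3,5-dimethoxybenzoic acid and the phenol of 2.

Step 8
Reactants: 9 rings F-E-D-C-B aldehyde
Product: 10 TMB-Syr4-OH (rings F-E-D-C-B acid; the CHO of 9 turned into CO2H)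
Conditions: NaClO2, NaH2PO4, 2-methyl-2-butene, t-BuOH/THF/H2O, 0 °C to rt; then dilute HCl to pH 3
Reagents that add atoms: sodium chlorite NaClO2, [Na+].[O-]Cl=O
Why: Pinnick oxidation as in step 2, again touching only the terminal aldehyde and leaving the four aryl ester links intact.

Step 9
Reactants: 10 TMB-Syr4-OH; 11 2,4,6-trimethoxyphenol
Product: 12 2,4,6-trimethoxyphenyl ester of acid 10 (TMB-Syr4-O-C6H2(OMe)3; hexa-aryl pentaester, rings A to F)
Conditions: DIC (1.3 equiv), DMAP (0.3 equiv), 11 (1.5 equiv), CH2Cl2, rt, argon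
Reagents that add atoms: none
Why: Steglich esterification, with the electron-rich and oxidation-prone phenol 11 used in excess under argon so that acylation of its hindered hydroxyl outruns rearrangement of the O-acylisourea and installs ring A as the fifth ester link.

Step 10
Reactants: 12 hexa-aryl pentaester
Product: 13 tetradecamethyl ether of the target (rings A to F joined by five diaryl ether oxygens, fourteen OMe groups)
Conditions: Pd(OAc)2 (10 mol % per ester link), dcypt (20 mol % per ester link), anhydrous K3PO4, mesitylene (0.02 M), 160 °C, slow argon sweep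
Reagents that add atoms: none
Why: Proposed new method: zerovalent palladium, formed from Pd(OAc)2 and excess dcypt, should insert into each C(acyl)-O bond of 12, the resulting acyl palladium aryloxide should lose CO by aryl migration to the metal and CO dissociation, and aryl-aryloxide reductive elimination from divalent palladium should then form the O-C4 bond, so that the order of rings A to F written in the esters is copied into the ethers. The closest known reaction type is the decarbonylative etherification of aryl azinecarboxylates and electron-poor aryl benzoates to diaryl ethers with Pd(OAc)2 or Ni(cod)2 and dcypt, which has not been shown on alkoxy-substituted carbocyclic benzoates of 2,6-disubstituted phenols or at several ester links of one molecule. No ring is closed and no stereocentre is formed. The step needs insertion at C(acyl)-O rather than at C(aryl)-O or C-OMe, and the substrate secures this because every aryloxy carbon C1 is shielded by methoxy groups at C2 and C6, every acyl group sits on C4 between the unsubstituted C3 and C5, and the methyl ethers meet no nucleophile or reductant that could turn over a C-OMe insertion. It also needs each metal centre to eliminate with its own aryloxide before aryloxide exchange can shuffle the sequence, which is favoured by the chelating ligand, by the bulk of the di-ortho-substituted aryloxide, by a metal-bound C4 whose two meta methoxy groups withdraw inductively, and by the absence of any free phenol. CO is carried off in the argon stream so that it neither reinserts nor saturates the catalyst.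

Step 11
Reactants: 13 tetradecamethyl ether
Product: 14 target CNP0187343.0 (the tetradecaphenol)
Conditions: BBr3 (2 equiv per OMe), CH2Cl2, -78 °C to rt, argon; then degassed H2O, 0 °C; Sephadex LH-20 or C18 purification under argon
Reagents that add atoms: none
Why: Lewis acid cleavage of aryl methyl ethers, in which boron binds each methoxy oxygen and bromide removes the methyl group by SN2 displacement, whereas the five diaryl ether oxygens carry no sp3 carbon and are untouched, so that hydrolysis of the aryl borates releases all fourteen phenols.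

**Compound list**

1 | 3,4,5-trimethoxybenzoic acid | COc1cc(C(=O)O)cc(OC)c1OC | starting material
2 | syringaldehyde (4-hydroxy-3,5-dimethoxybenzaldehyde) | COc1cc(C=O)cc(OC)c1O | starting material
3 | 4-formyl-2,6-dimethoxyphenyl 3,4,5-trimethoxybenzoate (rings F-E aldehyde) | COc1cc(C(=O)Oc2c(OC)cc(C=O)cc2OC)cc(OC)c1OC | intermediate
4 | 3,5-dimethoxy-4-[(3,4,5-trimethoxybenzoyl)oxy]benzoic acid (TMB-Syr-OH) | COc1cc(C(=O)Oc2c(OC)cc(C(=O)O)cc2OC)cc(OC)c1OC | intermediate
5 | 4-formyl-2,6-dimethoxyphenyl 3,5-dimethoxy-4-[(3,4,5-trimethoxybenzoyl)oxy]benzoate (rings F-E-D aldehyde) | COc1cc(C(=O)Oc2c(OC)cc(C(=O)Oc3c(OC)cc(C=O)cc3OC)cc2OC)cc(OC)c1OC | intermediate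
6 | 4-({3,5-dimethoxy-4-[(3,4,5-trimethoxybenzoyl)oxy]benzoyl}oxy)-3,5-dimethoxybenzoic acid (TMB-Syr2-OH) | COc1cc(C(=O)Oc2c(OC)cc(C(=O)Oc3c(OC)cc(C(=O)O)cc3OC)cc2OC)cc(OC)c1OC | intermediate
7 | 4-formyl-2,6-dimethoxyphenyl ester of acid 6 (rings F-E-D-C aldehyde) | COc1cc(C(=O)Oc2c(OC)cc(C(=O)Oc3c(OC)cc(C(=O)Oc4c(OC)cc(C=O)cc4OC)cc3OC)cc2OC)cc(OC)c1OC | intermediate
8 | TMB-Syr3-OH (rings F-E-D-C acid) | COc1cc(C(=O)Oc2c(OC)cc(C(=O)Oc3c(OC)cc(C(=O)Oc4c(OC)cc(C(=O)O)cc4OC)cc3OC)cc2OC)cc(OC)c1OC | intermediate
9 | 4-formyl-2,6-dimethoxyphenyl ester of acid 8 (rings F-E-D-C-B aldehyde) | COc1cc(C(=O)Oc2c(OC)cc(C(=O)Oc3c(OC)cc(C(=O)Oc4c(OC)cc(C(=O)Oc5c(OC)cc(C=O)cc5OC)cc4OC)cc3OC)cc2OC)cc(OC)c1OC | intermediate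
10 | TMB-Syr4-OH (rings F-E-D-C-B acid) | COc1cc(C(=O)Oc2c(OC)cc(C(=O)Oc3c(OC)cc(C(=O)Oc4c(OC)cc(C(=O)Oc5c(OC)cc(C(=O)O)cc5OC)cc4OC)cc3OC)cc2OC)cc(OC)c1OC | intermediate
11 | 2,4,6-trimethoxyphenol | COc1cc(OC)c(O)c(OC)c1 | starting material
12 | 2,4,6-trimethoxyphenyl ester of acid 10 (hexa-aryl pentaester, rings A to F) | COc1cc(OC)c(OC(=O)c2cc(OC)c(OC(=O)c3cc(OC)c(OC(=O)c4cc(OC)c(OC(=O)c5cc(OC)c(OC(=O)c6cc(OC)c(OC)c(OC)c6)c(OC)c5)c(OC)c4)c(OC)c3)c(OC)c2)c(OC)c1 | intermediate
13 | tetradecamethyl ether of the target | COc1cc(OC)c(Oc2cc(OC)c(Oc3cc(OC)c(Oc4cc(OC)c(Oc5cc(OC)c(Oc6cc(OC)c(OC)c(OC)c6)c(OC)c5)c(OC)c4)c(OC)c3)c(OC)c2)c(OC)c1 | intermediate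
14 | CNP0187343.0 | Oc1cc(O)c(Oc2cc(O)c(Oc3cc(O)c(Oc4cc(O)c(Oc5cc(O)c(Oc6cc(O)c(O)c(O)c6)c(O)c5)c(O)c4)c(O)c3)c(O)c2)c(O)c1 | target

**Step count**

Total steps: 11. Longest linear sequence: 11 steps (1 and 2 to 14).

**Steps most likely to fail**

Step 10 (fivefold CO extrusion). Insertion at the less activated links or CO loss may stall while CO saturates the palladium, leaving mixed ester-ether chains. Aryloxide exchange between palladium centres, or onto ester carbonyls still present, may shuffle the ring order, and protodepalladation may cut chains. The fallback uses known chemistry and makes the ethers one at a time; it sets out from 11 and returns at 13. Commercial 4-bromo-2,6-dimethoxyphenol is benzylated (BnBr, K2CO3, DMF) to 2-(benzyloxy)-5-bromo-1,3-dimethoxybenzene F1. Copper-catalysed Ullmann ether coupling of 11 with F1 (CuI, picolinic acid, K3PO4, DMSO, 100 °C) should give the rings A-B benzyl ether 2-[4-(benzyloxy)-3,5-dimethoxyphenoxy]-1,3,5-trimethoxybenzene F2. Hydrogenolysis (H2, Pd/C, EtOAc/MeOH) should then give the rings A-B phenol 2,6-dimethoxy-4-(2,4,6-trimethoxyphenoxy)phenol F3. The same pair of operations with F1 adds ring C (rings A-B-C benzyl ether F4, rings A-B-C phenol F5), ring D (rings A-B-C-D benzyl ether F6, rings A-B-C-D phenol F7) and ring E (rings A-B-C-D-E benzyl ether F8, rings A-B-C-D-E phenol F9). A last Ullmann coupling of F9 with commercial 5-bromo-1,2,3-trimethoxybenzene under the same conditions gives 13.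

Step 11 (fourteenfold demethylation). Cleavage may stop short of all fourteen ethers, and the free polyphenol, above all the pyrogallol-type ring F, may oxidise in air during isolation, so that direct purification gives mixtures. The fallback isolates the product through a stable derivative; it sets out from 13 and returns at 14. After the BBr3 treatment and aqueous quench the crude polyphenol is not purified but acetylated at once (Ac2O, pyridine, DMAP, rt) to the tetradecaacetate of the target F10. F10 is stable to air and silica, so it can be separated from under-demethylated congeners by chromatography. Acid-catalysed methanolysis of pure F10 (HCl from AcCl in degassed MeOH, rt, argon) followed by evaporation of methanol and methyl acetate should then deliver 14 without further chromatography.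

Step 9 (attachment of ring A). The hindered, electron-rich phenol 11 may be acylated too slowly by the bulky pentameric acyl donor, so that O-to-N acyl shift in the O-acylisourea and ester interchange along the chain compete. The fallback attaches ring A to a small, reactive acyl donor first and closes the chain by a coupling of the kind used in steps 3, 5 and 7. It sets out from 8 and 11 and returns at 12, so steps 7 and 8 fall away. Commercial 4-(benzyloxy)-3,5-dimethoxybenzoic acid is converted ((COCl)2, catalytic DMF, CH2Cl2) into 4-(benzyloxy)-3,5-dimethoxybenzoyl chloride F11. F11 acylates 11 (Et3N, DMAP, CH2Cl2, 0 °C to rt, argon) to give 2,4,6-trimethoxyphenyl 4-(benzyloxy)-3,5-dimethoxybenzoate F12. Hydrogenolysis (H2, Pd/C, EtOAc) frees the rings A-B phenol 2,4,6-trimethoxyphenyl 4-hydroxy-3,5-dimethoxybenzoate F13. Steglich esterification of acid 8 with F13 (DIC, DMAP, CH2Cl2) then gives 12.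

**Further compounds**

F1 | step 10 | 2-(benzyloxy)-5-bromo-1,3-dimethoxybenzene | COc1cc(Br)cc(OC)c1OCc1ccccc1
F2 | step 10 | 2-[4-(benzyloxy)-3,5-dimethoxyphenoxy]-1,3,5-trimethoxybenzene (rings A-B benzyl ether) | COc1cc(OC)c(Oc2cc(OC)c(OCc3ccccc3)c(OC)c2)c(OC)c1
F3 | step 10 | 2,6-dimethoxy-4-(2,4,6-trimethoxyphenoxy)phenol (rings A-B phenol) | COc1cc(OC)c(Oc2cc(OC)c(O)c(OC)c2)c(OC)c1
F4 | step 10 | rings A-B-C benzyl ether | COc1cc(OC)c(Oc2cc(OC)c(Oc3cc(OC)c(OCc4ccccc4)c(OC)c3)c(OC)c2)c(OC)c1
F5 | step 10 | rings A-B-C phenol | COc1cc(OC)c(Oc2cc(OC)c(Oc3cc(OC)c(O)c(OC)c3)c(OC)c2)c(OC)c1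
F6 | step 10 | rings A-B-C-D benzyl ether | COc1cc(OC)c(Oc2cc(OC)c(Oc3cc(OC)c(Oc4cc(OC)c(OCc5ccccc5)c(OC)c4)c(OC)c3)c(OC)c2)c(OC)c1
F7 | step 10 | rings A-B-C-D phenol | COc1cc(OC)c(Oc2cc(OC)c(Oc3cc(OC)c(Oc4cc(OC)c(O)c(OC)c4)c(OC)c3)c(OC)c2)c(OC)c1
F8 | step 10 | rings A-B-C-D-E benzyl ether | COc1cc(OC)c(Oc2cc(OC)c(Oc3cc(OC)c(Oc4cc(OC)c(Oc5cc(OC)c(OCc6ccccc6)c(OC)c5)c(OC)c4)c(OC)c3)c(OC)c2)c(OC)c1
F9 | step 10 | rings A-B-C-D-E phenol | COc1cc(OC)c(Oc2cc(OC)c(Oc3cc(OC)c(Oc4cc(OC)c(Oc5cc(OC)c(O)c(OC)c5)c(OC)c4)c(OC)c3)c(OC)c2)c(OC)c1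
F10 | step 11 | tetradecaacetate of the target | CC(=O)Oc1cc(OC(C)=O)c(Oc2cc(OC(C)=O)c(Oc3cc(OC(C)=O)c(Oc4cc(OC(C)=O)c(Oc5cc(OC(C)=O)c(Oc6cc(OC(C)=O)c(OC(C)=O)c(OC(C)=O)c6)c(OC(C)=O)c5)c(OC(C)=O)c4)c(OC(C)=O)c3)c(OC(C)=O)c2)c(OC(C)=O)c1
F11 | step 9 | 4-(benzyloxy)-3,5-dimethoxybenzoyl chloride | COc1cc(C(Cl)=O)cc(OC)c1OCc1ccccc1
F12 | step 9 | 2,4,6-trimethoxyphenyl 4-(benzyloxy)-3,5-dimethoxybenzoate | COc1cc(OC)c(OC(=O)c2cc(OC)c(OCc3ccccc3)c(OC)c2)c(OC)c1
F13 | step 9 | 2,4,6-trimethoxyphenyl 4-hydroxy-3,5-dimethoxybenzoate | COc1cc(OC)c(OC(=O)c2cc(OC)c(O)c(OC)c2)c(OC)c1
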